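The 1,2-dioxan-3-ol ring is cut into three pieces: C3–C4 from 3-methylpentane-2,4-dione, C5–C6 from a 2-methylalk-1-ene and O1–O2 from air. One manganese-mediated radical operation forges C4–C5, C6–O1 and O2–C3 and closes the ring. It exploits the fact that C6 is a fully substituted peroxy carbon (a tertiary radical site) lying 1,4 to the hemiketal carbon C3 (a ketone in disguise). The alkene partner already holds the C8 methyl centre, set by Evans alkylation, and a phenylalkyne that stands in for the radical-sensitive cis-styrene. Deacetylation, epimer separation and semi-hydrogenation then give the target.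

Key step: step 6

Remark on numbering: ring atoms are O1–O2–C3(OH)–C4–C5–C6; C7 is the side-chain CH2 and C8 the methyl-bearing CH.

Remark on epimers: step 6 is expected to give both C6 epimers. The 6S series is drawn and numbered (14–17); the 6R series travels with it until the chromatography of step 7.

Step 1
Reactants: 1 phenylacetylene; 2 1-bromo-5-chloropentane
Product: 4 (7-chlorohept-1-yn-1-yl)benzene, via lithium phenylacetylide 3 (not isolated)
Conditions: n-BuLi, THF, −78 °C; then 2, DMPU, −78 °C → rt
Reagents that add atoms: none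
Why: SN2 alkylation of a lithium acetylide, in which bromide leaves far faster than chloride, so a single C–C bond should form and the chloride remains for Grignard formation.

Step 2
Reactants: 5 (R)-4-benzyl-3-propionyloxazolidin-2-one; 6 3-bromo-2-methylprop-1-ene
Product: 8 (R)-4-benzyl-3-[(S)-2,4-dimethylpent-4-enoyl]oxazolidin-2-one, via sodium Z-enolate 7 (not isolated)
Conditions: NaN(SiMe3)2, THF, −78 °C; then 6, −78 → −40 °C
Reagents that add atoms: none
Why: Evans asymmetric alkylation: the chelated Z-enolate 7 is shielded on one face by the benzyl group of the (R)-auxiliary, so the allylic bromide should enter from the opposite face and set the (S)-configured methyl-bearing carbon (the future C8), the minor diastereomer being removable by chromatography.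

Step 3
Reactants: 8 (R)-4-benzyl-3-[(S)-2,4-dimethylpent-4-enoyl]oxazolidin-2-one
Product: 9 (S)-2,4-dimethylpent-4-en-1-ol
Conditions: LiBH4, H2O (1 equiv), Et2O, 0 °C
Reagents that add atoms: none
Why: Reductive cleavage of the N-acyl oxazolidinone by borohydride at the exocyclic carbonyl, which involves no enolisation and should therefore keep the new stereocentre intact and leave the alkene untouched (the volatile alcohol is concentrated cold and used directly).

Step 4
Reactants: 9 (S)-2,4-dimethylpent-4-en-1-ol
Product: 10 (S)-2,4-dimethylpent-4-en-1-yl 4-methylbenzenesulfonate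
Conditions: TsCl, Et3N, DMAP (cat.), CH2Cl2, 0 °C → rt
Reagents that add atoms: p-toluenesulfonyl chloride, Cc1ccc(cc1)S(Cl)(=O)=O
Why: Standard sulfonylation of a primary alcohol under nucleophilic catalysis, remote from the stereocentre.

Step 5
Reactants: 4 (7-chlorohept-1-yn-1-yl)benzene; 10 (S)-2,4-dimethylpent-4-en-1-yl 4-methylbenzenesulfonate
Product: 12 [(9R)-9,11-dimethyldodec-11-en-1-yn-1-yl]benzene, via alkynyl Grignard reagent 11 (not isolated)
Conditions: 4, Mg, I2 (cat.), THF, reflux; then 10, Li2CuCl4 (cat.), THF, −78 °C → rt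
Reagents that add atoms: none
Why: Copper-catalysed alkyl–alkyl cross-coupling of a primary Grignard reagent with a primary tosylate, an SN2-like displacement at CH2 that leaves the adjacent stereocentre untouched (its descriptor changes from S to R only through the priority rules) and tolerates the internal aryl alkyne and the 1,1-disubstituted alkene.

Step 6
Reactants: 12 [(9R)-9,11-dimethyldodec-11-en-1-yn-1-yl]benzene; 13 3-methylpentane-2,4-dione
Product: 15 1-[(3S,4R,6S)-3-hydroxy-3,4,6-trimethyl-6-[(2R)-2-methyl-10-phenyldec-9-yn-1-yl]-1,2-dioxan-4-yl]ethan-1-one, via open-chain hydroperoxy diketone 14 (not isolated)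
Conditions: Mn(OAc)3·2H2O (10 mol%), Mn(OAc)2·4H2O (10 mol%), 13 (3 equiv), AcOH, air, 23 °C
Reagents that add atoms: dioxygen, O=O
Why: Trivalent manganese oxidises the enol of 13 to the electrophilic tertiary C4 radical, which adds to the CH2 terminus of the alkene (C4–C5); the tertiary C6 radical captures O2 (C6–O1), divalent manganese reduces the peroxyl radical (returning the trivalent oxidant), and hydroperoxide 14 closes onto one of its two equivalent acetyl groups (O2–C3). This is the established manganese-acetate aerobic peroxycyclisation of 1,3-dicarbonyl compounds with 1,1-disubstituted alkenes to 1,2-dioxan-3-ols. The single ring closes by 6-exo-trig attack of the terminal hydroperoxide oxygen on the acetyl carbonyl. C6 forms when O2 meets a planar radical with only the C8 centre nearby, so no useful facial bias is expected and both C6 epimers should form; C3 and C4 arise together in the reversible hemiketalisation and settle thermodynamically (anomeric hydroxyl), which is immaterial because C4 is reset in step 7. The step needs chemoselectivity for the terminal alkene over the aryl alkyne and attack at CH2 instead of the substituted carbon; both follow from the unhindered, electron-rich 1,1-dialkylethene giving a tertiary radical, whereas addition to the internal alkyne would give a less stable vinyl radical at a hindered carbon.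

Step 7
Reactants: 15 1-[(3S,4R,6S)-3-hydroxy-3,4,6-trimethyl-6-[(2R)-2-methyl-10-phenyldec-9-yn-1-yl]-1,2-dioxan-4-yl]ethan-1-one
Product: 17 (3S,4R,6S)-3,4,6-trimethyl-6-[(2R)-2-methyl-10-phenyldec-9-yn-1-yl]-1,2-dioxan-3-ol, via open-chain hydroperoxy ketone 16 (not isolated)
Conditions: K2CO3, MeOH, 0 °C → rt; then SiO2 chromatography (normal-phase HPLC if needed) to separate the diastereomers
Reagents that add atoms: none
Why: Retro-Claisen cleavage: 15 stands in ring-chain equilibrium with its open tautomer 14, a non-enolisable 2,2-disubstituted 1,3-diketone from which methoxide removes one acetyl group as methyl acetate, and the resulting γ-hydroperoxy ketone 16 recloses, C4 equilibrating through its enolate with at most a small preference for the desired epimer (large C6 chain equatorial) and C3 following it by reversible hemiketalisation (C3 methyl equatorial and trans to the C4 methyl, anomeric hydroxyl axial), whereas the fixed 6R series and the C4 epimer are removed by chromatography.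

Step 8
Reactants: 17 (3S,4R,6S)-3,4,6-trimethyl-6-[(2R)-2-methyl-10-phenyldec-9-yn-1-yl]-1,2-dioxan-3-ol
Product: 18 (3S,4R,6S)-3,4,6-trimethyl-6-[(2R,9Z)-2-methyl-10-phenyldec-9-en-1-yl]-1,2-dioxan-3-ol
Conditions: H2 (1 atm), Pd/CaCO3 poisoned with Pb(OAc)2, quinoline, EtOAc, 0 °C → rt, stopped after one equivalent of H2
Reagents that add atoms: none
Why: Lindlar semi-hydrogenation: syn addition of one equivalent of H2 on lead- and quinoline-poisoned palladium should give the Z-alkene and stop there, and the deactivated catalyst is expected to spare the hindered dialkyl peroxide.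

Compound list
1 | phenylacetylene | C#Cc1ccccc1 | starting material
2 | 1-bromo-5-chloropentane | ClCCCCCBr | starting material
3 | lithium phenylacetylide | [Li+].[C-]#Cc1ccccc1 | intermediate
4 | (7-chlorohept-1-yn-1-yl)benzene | ClCCCCCC#Cc1ccccc1 | intermediate
5 | (R)-4-benzyl-3-propionyloxazolidin-2-one | CCC(=O)N1C(=O)OC[C@H]1Cc1ccccc1 | starting material
6 | 3-bromo-2-methylprop-1-ene | C=C(C)CBr | starting material
7 | sodium (Z)-enolate of 5 | C/C=C(\[O-])N1C(=O)OC[C@H]1Cc1ccccc1.[Na+] | intermediate
8 | (R)-4-benzyl-3-[(S)-2,4-dimethylpent-4-enoyl]oxazolidin-2-one | C[C@H](C(=O)N1C(=O)OC[C@H]1Cc1ccccc1)CC(C)=C | intermediate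
9 | (S)-2,4-dimethylpent-4-en-1-ol | C[C@H](CO)CC(C)=C | intermediate
10 | (S)-2,4-dimethylpent-4-en-1-yl 4-methylbenzenesulfonate | C[C@H](COS(=O)(=O)c1ccc(C)cc1)CC(C)=C | intermediate
11 | (7-phenylhept-6-yn-1-yl)magnesium chloride | Cl[Mg]CCCCCC#Cc1ccccc1 | intermediate
12 | [(9R)-9,11-dimethyldodec-11-en-1-yn-1-yl]benzene | C[C@H](CCCCCCC#Cc1ccccc1)CC(C)=C | intermediate
13 | 3-methylpentane-2,4-dione | CC(=O)C(C)C(C)=O | starting material
14 | 3-[(2S,4R)-2-hydroperoxy-2,4-dimethyl-12-phenyldodec-11-yn-1-yl]-3-methylpentane-2,4-dione | C[C@H](CCCCCCC#Cc1ccccc1)C[C@](C)(OO)CC(C)(C(C)=O)C(C)=O | intermediate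
15 | 1-[(3S,4R,6S)-3-hydroxy-3,4,6-trimethyl-6-[(2R)-2-methyl-10-phenyldec-9-yn-1-yl]-1,2-dioxan-4-yl]ethan-1-one | C[C@H](CCCCCCC#Cc1ccccc1)C[C@@]1(C)C[C@](C)(C(C)=O)[C@@](C)(O)OO1 | intermediate
16 | (5S,7R)-5-hydroperoxy-3,5,7-trimethyl-15-phenylpentadec-14-yn-2-one (C3 epimers) | C[C@H](CCCCCCC#Cc1ccccc1)C[C@](C)(OO)CC(C)C(C)=O | intermediate
17 | (3S,4R,6S)-3,4,6-trimethyl-6-[(2R)-2-methyl-10-phenyldec-9-yn-1-yl]-1,2-dioxan-3-ol | C[C@H](CCCCCCC#Cc1ccccc1)C[C@@]1(C)C[C@@H](C)[C@@](C)(O)OO1 | intermediate
18 | (3S,4R,6S)-3,4,6-trimethyl-6-[(2R,9Z)-2-methyl-10-phenyldec-9-en-1-yl]-1,2-dioxan-3-ol | C[C@H](CCCCCC/C=C\c1ccccc1)C[C@@]1(C)C[C@@H](C)[C@@](C)(O)OO1 | target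

Total step count: 8. Longest linear sequence: 7 (steps 2–8, from 5).

Steps most likely to fail

Step 6. The hindered tertiary diketone radical may add slowly, and the C6 peroxyl radical may fragment or abstract hydrogen before it is reduced and cyclised, so that little cyclic peroxide forms; in any case O2 capture is not face-selective, so about half of the material should carry the wrong C6 configuration. The fallback sets out from 12 and 13 and returns at 15. It makes the C4–C5 bond by ionic alkylation and the C6–O bond by cobalt-hydride hydroperoxidation. Ene-type allylic chlorination of 12 (Ca(OCl)2, CO2, CH2Cl2/H2O, 0 °C) should give [(9R)-11-(chloromethyl)-9-methyldodec-11-en-1-yn-1-yl]benzene F1. C-alkylation of 13 with it (K2CO3, NaI, acetone, reflux) should give 3-methyl-3-[(4R)-4-methyl-2-methylidene-12-phenyldodec-11-yn-1-yl]pentane-2,4-dione F2. Mukaiyama–Isayama hydroperoxysilylation (Co(acac)2, O2, Et3SiH, ClCH2CH2Cl, rt) should place the peroxy group at the tertiary carbon and give 3-[(4R)-2,4-dimethyl-12-phenyl-2-[(triethylsilyl)peroxy]dodec-11-yn-1-yl]-3-methylpentane-2,4-dione F3 as both C2 epimers. A trace of HCl in MeOH would then free hydroperoxide 14, the same open-chain intermediate as in step 6, which closes to 15.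

Step 7. The carbonate may open the hemiketal and degrade the hydroperoxide anion (base-induced O–O fragmentation) faster than the acetyl group is lost; separation of the four ring diastereomers may also be laborious (the C4 epimer of the 6S series can be re-equilibrated under the same conditions). The fallback sets out from 12 and returns at 17. It replaces the extra acyl group by an ester that leaves under acid. The peroxycyclisation of step 6, run with commercial tert-butyl 2-methyl-3-oxobutanoate in place of 13, should give tert-butyl (6S)-3-hydroxy-3,4,6-trimethyl-6-[(2R)-2-methyl-10-phenyldec-9-yn-1-yl]-1,2-dioxane-4-carboxylate F4. CF3CO2H in CH2Cl2 at 0 °C would cleave the ester to (6S)-3-hydroxy-3,4,6-trimethyl-6-[(2R)-2-methyl-10-phenyldec-9-yn-1-yl]-1,2-dioxane-4-carboxylic acid F5. Its ring-opened β-keto acid form should lose CO2 on gentle warming to give 16 and hence 17 after the same chromatographic separation.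

Step 8. Hydrogenolysis of the O–O bond on palladium (most likely through the small share of ring-opened hydroperoxide) or over-reduction and Z/E isomerisation may compete with semi-hydrogenation. The fallback sets out from 17 and returns at 18. It locks the hemiketal before the reduction. TsOH (cat.) and HC(OMe)3 in MeOH should give (3S,4R,6S)-3-methoxy-3,4,6-trimethyl-6-[(2R)-2-methyl-10-phenyldec-9-yn-1-yl]-1,2-dioxane F6, a peroxyketal with no hydroperoxide tautomer. The same poisoned-palladium semi-hydrogenation would give (3S,4R,6S)-3-methoxy-3,4,6-trimethyl-6-[(2R,9Z)-2-methyl-10-phenyldec-9-en-1-yl]-1,2-dioxane F7. Dilute aqueous acid (TsOH, THF/H2O, rt) would then exchange methoxy for hydroxyl and return 18.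

Further compounds
F1 | step 6 | [(9R)-11-(chloromethyl)-9-methyldodec-11-en-1-yn-1-yl]benzene | C[C@H](CCCCCCC#Cc1ccccc1)CC(=C)CCl
F2 | step 6 | 3-methyl-3-[(4R)-4-methyl-2-methylidene-12-phenyldodec-11-yn-1-yl]pentane-2,4-dione | C[C@H](CCCCCCC#Cc1ccccc1)CC(=C)CC(C)(C(C)=O)C(C)=O
F3 | step 6 | 3-[(4R)-2,4-dimethyl-12-phenyl-2-[(triethylsilyl)peroxy]dodec-11-yn-1-yl]-3-methylpentane-2,4-dione (both C2 epimers) | C[C@H](CCCCCCC#Cc1ccccc1)CC(C)(OO[Si](CC)(CC)CC)CC(C)(C(C)=O)C(C)=O
F4 | step 7 | tert-butyl (6S)-3-hydroxy-3,4,6-trimethyl-6-[(2R)-2-methyl-10-phenyldec-9-yn-1-yl]-1,2-dioxane-4-carboxylate | C[C@H](CCCCCCC#Cc1ccccc1)C[C@@]1(C)CC(C)(C(=O)OC(C)(C)C)C(C)(O)OO1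
F5 | step 7 | (6S)-3-hydroxy-3,4,6-trimethyl-6-[(2R)-2-methyl-10-phenyldec-9-yn-1-yl]-1,2-dioxane-4-carboxylic acid | C[C@H](CCCCCCC#Cc1ccccc1)C[C@@]1(C)CC(C)(C(=O)O)C(C)(O)OO1
F6 | step 8 | (3S,4R,6S)-3-methoxy-3,4,6-trimethyl-6-[(2R)-2-methyl-10-phenyldec-9-yn-1-yl]-1,2-dioxane | C[C@H](CCCCCCC#Cc1ccccc1)C[C@@]1(C)C[C@@H](C)[C@@](C)(OC)OO1
F7 | step 8 | (3S,4R,6S)-3-methoxy-3,4,6-trimethyl-6-[(2R,9Z)-2-methyl-10-phenyldec-9-en-1-yl]-1,2-dioxane | C[C@H](CCCCCC/C=C\c1ccccc1)C[C@@]1(C)C[C@@H](C)[C@@](C)(OC)OO1
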